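The earlier runs and the new flask were computed for an exercise; the scatter is artificial.

Take the beta run and ask what stops it while electrophile remains.

in all of them: electrophile 0.20 M; gas 12 mM (held)

| charge | nucleophile | remark | time |
|---|---|---|---|
| beta | 0.10 M | run made earlier |  |
| alpha | 0.30 M | run made earlier |  |
| Saturday's | 0.180 M |  | 8.0 d |
| Sunday's | 0.270 M |  | 8.0 d |
| Monday's | 0.400 M |  | 8.0 d |

| run | time / d | electrophile / % | target / % |
|---|---|---|---|
| beta | 0.333 | 88 | 10 |
| beta | 0.625 | 80 | 13 |
| beta | 1.04 | 71 | 16 |
| beta | 2.00 | 61 | 21 |
| beta | 4.00 | 58 | 25 |
| alpha | 0.833 | 49 | 44 |
| alpha | 1.67 | 34 | 58 |
| alpha | 2.50 | 28 | 63 |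
| alpha | 3.00 | 26 | 67 |
| alpha | 4.00 | 24 | 69 |

(each reading ± 1.5 percentage points)

* part of the electrophile that has reacted at the end, Saturday's
* part of the electrophile that has reacted at the end, Sunday's
* part of the electrophile that has reacted at the end, Monday's
* what raising the concentration of nucleophile from its lowest to its highest value here does to the part of the electrophile that has reacted (changes below 5 percentage points count as none) (no change / it rises / it falls)

- at the start none of free base is dissolved
- what was read earlier has a scatter of 1.5 percentage points, one standard deviation
- steps that have been proposed: acid set free + free base <-> salt of the base; electrophile <-> dormant form; nucleophile + acid set free <-> protonated nucleophile; electrophile + nucleophile -> acid set free + target; gas <-> free base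
- what has gone from electrophile into another species counts as reacted, even if it can come back

I follow the flask in slow motion.

1. First instants. c(free base) starts at nil and the gas feeds it. Electrophile meets nucleophile, and each target sets one acid free. The alpha run already reads target 44% at 0.833 d.

2. Middle. The last reading of the beta run is target 25%, so c(target) reads 0.0500 M from 0.10 M of nucleophile. I therefore take each target to cost two nucleophile, the second ending as protonated nucleophile.

3. The rule. For Saturday's flask 45.0% is the target ceiling, charged c(nucleophile) over 2 times charged c(electrophile). The beta run's ceiling is 25.0%, and its last reading matches that within the scatter of 1.5 percentage points, so I leave any gain from free base out.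

4. Correction. The percent missing from electrophile plus target is dormant form. Its ratio to electrophile reads 0.293 in the beta run and 0.292 in the alpha run.

5. End. The beta run reads its ceiling at 4.00 d, and 8.0 d is twice that. I therefore put target at the ceiling and split the remainder by the ratio. Saturday's gives 57.5% reacted. Sunday's ceiling of 67.5% gives 74.9%. Monday's ceiling is 100%, which gives me no stop short of the charge, so I reckon no figure of my own for Monday's.

The forecast says “Acid set free takes up a second nucleophile, so each target costs two nucleophile.” It gives 59% (56% to 64%), 75% (72% to 80%) and 93% (90% to 96%), and for the trend, it rises. My Saturday's figure is lower than the forecast's.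

The flask gives 60.1%, 75.9% and 93.2%. For the trend the answer is it rises, by 33 points.

    acid set free + free base ⇌ salt of the base (K = 120 /M, k = 1.50 /M/h)
    electrophile ⇌ dormant form (K = 0.360, k = 0.00620 /h)
    nucleophile + acid set free ⇌ protonated nucleophile, settled at all times (K = 21000 /M)
    electrophile + nucleophile → acid set free + target (k = 0.160 /M/h)
    gas ⇌ free base, rate k5*(csat - [free base]) (kL = 0.950 /h)

Saturday's flask ends with target 45.6% against the ceiling of 45.0%; acid set free, salt of the base and remaining nucleophile together shift that ceiling by 0.56 points. The difference in charged nucleophile is the main reason for the trend: the part reacted is 93.2% on Monday's charge and 60.1% on Saturday's. The neighbour of Monday's with 0.050 M of electrophile has a ceiling of 400%, so electrophile is the limiting reagent there, with 0.33% of its charge still unbound. Two nucleophile per target predict 75.0% of the nucleophile left, and that flask holds 75%.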